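**Plan**

1. Retrosynthesis: the C12=C13 bond is cut first (crossed aldol condensation of a C17 aldehyde with (E)-4-hydroxy-4-methylpent-2-enal). After a carbonyl is put back at C5 and O6 is tied to O11 through one silicon atom, C3–C4 and C6–C10 are cut together as a (4+3) cycloaddition.
2. Enabling feature: in the bicyclo[4.3.1]decane core the bridgeheads C4 (methyl) and C6 (hydroxyl) flank the one-carbon bridge C5, so C4–C5–C6 is the footprint of a cyclohexanone oxyallyl cation and the four-carbon bridge C10–C1–C2–C3 that of a 1,3-diene; O6 and O11 are 1,3-related and accept a silicon tether.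
3. Forward order: the six-membered ring (C4–C9) comes from 2-methylcyclohexane-1,3-dione; one step then closes the seven-membered ring and a temporary siladioxane; C5 is deoxygenated, silicon removed, C1=C2 hydrogenated, C9 inverted, and the dienal chain attached last.
4. Stereochemistry: a CBS desymmetrisation sets the C9 carbinol, which steers the diene to the opposite face of the cation (C4 and C6, absolute configuration); the (E)-diene and the tether set C10; the C11 hydroxyl directs hydrogenation to set C1; C9 is then inverted by oxidation and axial hydride delivery; 14E comes from trans-hydroalumination and 12E from thermodynamic condensation.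

Key step: step 10

Remarks and assumptions
- Atom labels (not IUPAC locants): C1 is the ring CH that carries the dienal, C2 and C3 the ring CH2 groups next to it, C4 the methyl-bearing bridgehead, C5 the one-carbon bridge, C6 the hydroxyl-bearing bridgehead, C7 and C8 CH2, C9 the secondary carbinol, C10 the ring CH that carries formyl carbon C11, C12 the enal α-carbon, C13–C16 the chain out to the tertiary carbinol, C17 the enal formyl carbon; On is the oxygen on Cn.
- Assumption: 4,4-diethoxybut-1-yne (3-butynal diethyl acetal) is taken as a catalogue compound; it carries C17 at the aldehyde oxidation level, so no primary alcohol has to be oxidised at C17 beside the free C9 carbinol at the end.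
- Assumption: the usual CBS model, with the quaternary C(Me)Cl carbon as the large group, is taken to hold for dione 2; if the sense proves opposite, (S)-Me-CBS is used instead.

**Route**

Step 1
Reactants: 1 2-methylcyclohexane-1,3-dione
Product: 2 2-chloro-2-methylcyclohexane-1,3-dione
Conditions: NCS, MeCN, 0 → 23 °C
Reagents that add atoms: N-chlorosuccinimide, O=C1CCC(=O)N1Cl
Why: Electrophilic α-chlorination of the enolised 2-alkyl-1,3-dione occurs at its only nucleophilic carbon and gives the non-enolisable, prochiral chloro dione.

Step 2
Reactants: 2 2-chloro-2-methylcyclohexane-1,3-dione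
Product: 3 (3S)-2-chloro-3-hydroxy-2-methylcyclohexan-1-one (C2 epimers carried together; the carbinol is the future C9)
Conditions: (R)-Me-CBS (0.2 equiv), catecholborane, toluene–CH2Cl2, −78 °C; MeOH quench
Reagents that add atoms: none
Why: Corey–Bakshi–Shibata reduction desymmetrises the 2,2-disubstituted 1,3-dione, the oxazaborolidine treating the quaternary carbon as the large and the ring CH2 as the small substituent so that hydride creates the (S)-carbinol; the configuration of the C(Me)Cl carbon does not matter because that centre is ionised in step 10.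

Step 3
Reactants: 3 (3S)-2-chloro-3-hydroxy-2-methylcyclohexan-1-one
Product: 4 (3S)-3-(tert-butyldimethylsilyloxy)-2-chloro-2-methylcyclohexan-1-one
Conditions: TBSOTf, 2,6-lutidine, CH2Cl2, −78 → 0 °C
Reagents that add atoms: tert-butyldimethylsilyl triflate, CC(C)(C)[Si](C)(C)OS(=O)(=O)C(F)(F)F
Why: Silyl triflate silylation of a hindered secondary alcohol under a non-nucleophilic buffer avoids epoxide closure or retro-aldol cleavage of the chlorohydrin ketone and installs the bulky group that later shields one face.

Step 4
Reactants: 4 (3S)-3-(tert-butyldimethylsilyloxy)-2-chloro-2-methylcyclohexan-1-one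
Product: 5 (5S)-5-(tert-butyldimethylsilyloxy)-6-chloro-6-methyl-1-(trimethylsilyloxy)cyclohex-1-ene
Conditions: LDA, TMSCl (in situ quench), THF, −78 °C
Reagents that add atoms: chlorotrimethylsilane, C[Si](C)(C)Cl
Why: Kinetic enolisation is possible only toward the CH2 side (the other α-carbon is quaternary), and O-silylation at −78 °C outpaces Favorskii chemistry, as is known for enol silanes of tertiary α-chloro ketones.

Step 5
Reactants: 5 (5S)-5-(tert-butyldimethylsilyloxy)-6-chloro-6-methyl-1-(trimethylsilyloxy)cyclohex-1-ene
Product: 7 (3S)-3-(tert-butyldimethylsilyloxy)-2-chloro-6-hydroxy-2-methylcyclohexan-1-one (epimers at the C–Cl and C–OH carbons), via trimethylsilyl ether 6 (not isolated)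
Conditions: mCPBA, NaHCO3, CH2Cl2, −20 → 0 °C; then 1 M HCl, THF, 0 °C
Reagents that add atoms: 3-chloroperoxybenzoic acid, OOC(=O)c1cccc(Cl)c1
Why: Rubottom oxidation (epoxidation of the enol silane, silyl migration, mild hydrolysis) places the hydroxyl on the future C6; its configuration is immaterial because C6 becomes trigonal in step 10.

Step 6
Reactants: 8 4,4-diethoxybut-1-yne
Product: 10 methyl 5,5-diethoxypent-2-ynoate, via lithium acetylide 9 (not isolated)
Conditions: n-BuLi, THF, −78 °C; ClCO2Me, −78 → 0 °C
Reagents that add atoms: methyl chloroformate, COC(=O)Cl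
Why: C-acylation of a lithium acetylide with a chloroformate is a standard route to ynoates, and the acetal is inert to the base.

Step 7
Reactants: 10 methyl 5,5-diethoxypent-2-ynoate
Product: 11 methyl (2E)-3-(2,2-diethoxyethyl)penta-2,4-dienoate
Conditions: CH2=CHMgBr (2.4 equiv), CuI (1.2 equiv), THF, −78 °C; sat. NH4Cl at −78 °C
Reagents that add atoms: vinylmagnesium bromide, C=C[Mg]Br
Why: Organocuprate conjugate addition to an ynoate at −78 °C is a syn carbometalation followed by protonation with retention, which places the vinyl group trans to the ester and so fixes the (E) geometry of the future C10=C1 bond.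

Step 8
Reactants: 11 methyl (2E)-3-(2,2-diethoxyethyl)penta-2,4-dienoate
Product: 12 (2E)-3-(2,2-diethoxyethyl)penta-2,4-dien-1-ol
Conditions: DIBAL-H, CH2Cl2, −78 °C; Rochelle salt
Reagents that add atoms: none
Why: DIBAL-H reduces the conjugated ester to the allylic alcohol by 1,2-addition without touching the diene geometry or the acetal.

Step 9
Reactants: 7 (3S)-3-(tert-butyldimethylsilyloxy)-2-chloro-6-hydroxy-2-methylcyclohexan-1-one; 13 dichlorodi(propan-2-yl)silane; 12 (2E)-3-(2,2-diethoxyethyl)penta-2,4-dien-1-ol
Product: 15 silicon-tethered α-chloro ketone (mixed diisopropylsilyl ketal joining the ketol oxygen of 7 to the oxygen of dienol 12), via chlorosilyl ether 14 (not isolated)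
Conditions: 13 (3 equiv), imidazole, CH2Cl2, 0 °C; excess 13 removed in vacuo; then 12, imidazole, DMAP (cat.), CH2Cl2, 0 → 23 °C
Reagents that add atoms: none
Why: Stepwise silylation with a dialkyldichlorosilane (hindered secondary ketol first with excess silane, then the primary allylic alcohol) is the standard assembly of unsymmetrical dialkoxysilane tethers, and imidazole is too weak a base to enolise the chloro ketone.

Step 10
Reactants: 15 silicon-tethered α-chloro ketone
Product: 17 silylene-bridged bicyclo[4.3.1]decenone (C5 ketone; C4 methyl; O6–Si(iPr)2–O11 siladioxane with C11 trans to O6 on the seven-membered ring; C9 OTBS anti to C3; C1=C2; 2,2-diethoxyethyl on C1), via oxyallyl cation 16 (not isolated)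
Conditions: Et3N (3 equiv), 3 M LiClO4 in Et2O, 0.005 M, 23 °C
Reagents that add atoms: none
Why: Proposed new method: Et3N enolises 15 toward C6 and lithium-assisted loss of chloride from C4 gives the siloxy-stabilised oxyallyl cation 16 (the C4 and C6 epimers of 15 converge), which the tethered diene captures across its termini, in concert or by C6–C10 bonding first and collapse of the allyl cation onto C4; the closest known reactions are the (4+3) cycloadditions of α-chlorocyclohexanone-derived oxyallyl cations with 1,3-dienes under Et3N/LiClO4–Et2O and the carbon-tethered intramolecular (4+3) cycloadditions of tertiary α-chloro cycloalkanones, neither of which has been run through a silicon tether on an oxygen substituent of the cation or with two quaternary bridgeheads formed at once. The seven-membered ring (C4–C5–C6–C10–C1–C2–C3) closes by cycloaddition, C3 bonding to C4 and C10 to C6, and the 1,3-dioxa-2-silinane (C6–O6–Si–O11–C11–C10) closes in the same event through the C6–C10 bond in a six-membered chair-like array. C4 and C6 are set together by the face of the planar cation that the diene takes, namely the face anti to the C9 silyloxy group, which A(1,2) strain with the C4 methyl group holds pseudoaxial; their mutual relationship is dictated by the bridge. C10 is set by the (E) geometry of C10=C1, which keeps C11 outside and within reach of O6, together with the extended arrangement in which the diene and its C1 side chain stay clear of the ether-solvated lithium oxide on C5, so that C11 ends up trans to O6 on the seven-membered ring. The step needs regiocontrol (C10 to C6 and C3 to C4), which the four-atom tether enforces because the reverse orientation cannot be spanned, and extended-over-compact selectivity, which is the least secure element; high dilution suppresses intermolecular capture.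

Step 11
Reactants: 17 silylene-bridged bicyclo[4.3.1]decenone
Product: 18 C5 alcohol of 17 (either C5 epimer)
Conditions: LiAlH4, Et2O, 0 °C
Reagents that add atoms: none
Why: The small hydride of LiAlH4 reaches a bridging carbonyl flanked by two quaternary carbons, as with bicyclo[3.3.1]nonan-9-ones, and either C5 epimer is acceptable because the centre becomes CH2 two steps later.

Step 12
Reactants: 18 C5 alcohol
Product: 20 C5 O-alkyl S-methyl xanthate, via potassium xanthate 19 (not isolated)
Conditions: KHMDS, THF, −78 °C; CS2, −78 °C; MeI, −78 → 0 °C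
Reagents that add atoms: carbon disulfide, S=C=S; iodomethane, CI
Why: Xanthate formation (alkoxide, CS2, MeI) is the least sterically demanding thioacylation of a hindered secondary alcohol, and deprotonation at −78 °C with immediate CS2 capture leaves the alkoxide little time to attack the neighbouring silicon.

Step 13
Reactants: 20 C5 xanthate
Product: 21 silylene-bridged bicyclo[4.3.1]decene with C5 as CH2
Conditions: Bu3SnH, AIBN, toluene, 110 °C
Reagents that add atoms: none
Why: Barton–McCombie deoxygenation gives the secondary C5 radical, which is reduced by the stannane; Chugaev elimination is excluded because C4 and C6 carry no hydrogen, and transannular addition to C1=C2 would need a four-membered ring.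

Step 14
Reactants: 21 deoxygenated silylene-bridged bicycle
Product: 22 ene triol (C6 tertiary OH; C9 OH; C11 OH; C1=C2)
Conditions: TBAF, THF, 23 → 50 °C
Reagents that add atoms: none
Why: Fluoride cleaves all three Si–O bonds (silylene and TBS) in one operation; with C5 now a methylene group the freed tertiary C6 alcohol is no longer an α-ketol and cannot rearrange.

Step 15
Reactants: 22 ene triol
Product: 23 saturated triol (H at C1 cis to C11; side chain on C1 trans to C11)
Conditions: H2 (1 atm), [Ir(cod)(PCy3)(py)]PF6 (10 mol %), CH2Cl2, 23 °C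
Reagents that add atoms: none
Why: Hydroxyl-directed hydrogenation with Crabtree's catalyst: the homoallylic C11 hydroxyl binds iridium and delivers H2 to the alkene face on which C11 lies, so H at C1 is cis to C11 and the acetal side chain trans to it, which is the C1 configuration of the target.

Step 16
Reactants: 23 saturated triol
Product: 24 keto aldehyde (C9 ketone; C11 aldehyde; C6 OH)
Conditions: Dess–Martin periodinane, NaHCO3, CH2Cl2, 0 → 23 °C
Reagents that add atoms: none
Why: Dess–Martin oxidation converts the secondary C9 alcohol into the ketone (erasing the centre once it has done its directing work) and the primary C11 alcohol into the aldehyde under buffered conditions, while the tertiary C6 alcohol is inert.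

Step 17
Reactants: 24 keto aldehyde
Product: 25 diol with inverted C9 (C9 OH equatorial and on the side of C3; C11 OH)
Conditions: NaBH4, MeOH, −20 → 0 °C
Reagents that add atoms: none
Why: Borohydride reduces both carbonyl groups; at C9 hydride enters axially from the convex face of the chair cyclohexanone, anti to the C3–C4 bond, giving the equatorial alcohol, which is the target configuration and also the more stable epimer.

Step 18
Reactants: 25 diol
Product: 26 C11 aldehyde (C9 OH and C6 OH free; diethyl acetal at C17)
Conditions: TEMPO (0.2 equiv), PhI(OAc)2, CH2Cl2, 23 °C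
Reagents that add atoms: none
Why: TEMPO/PhI(OAc)2 oxidation is selective for primary over secondary alcohols, so only C11 is oxidised and the hindered C9 carbinol and the tertiary alcohol remain.

Step 19
Reactants: 26 C11 aldehyde acetal
Product: 27 dialdehyde (C11 and C17 formyl groups)
Conditions: PPTS (cat.), acetone–H2O (10:1), 40 °C
Reagents that add atoms: water, O
Why: Mild acid-catalysed hydrolysis of the acyclic diethyl acetal frees the C17 aldehyde; the β-hydroxy aldehyde cannot dehydrate because its hydroxyl sits on a bridgehead.

Step 20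
Reactants: 28 2-methylbut-3-yn-2-ol
Product: 30 4-methylpent-2-yne-1,4-diol, via dilithio derivative 29 (not isolated)
Conditions: n-BuLi (2.2 equiv), THF, −78 → 0 °C; (CH2O)n, 0 → 23 °C; aq. NH4Cl
Reagents that add atoms: formaldehyde (as paraformaldehyde), C=O
Why: Hydroxymethylation of the dilithiated propargylic alcohol with formaldehyde is a standard acetylide addition.

Step 21
Reactants: 30 4-methylpent-2-yne-1,4-diol
Product: 31 (2E)-4-methylpent-2-ene-1,4-diol
Conditions: LiAlH4, THF, reflux
Reagents that add atoms: none
Why: Alkoxide-directed trans-hydroalumination of a propargylic alcohol by LiAlH4 gives the (E)-alkene after protonolysis.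

Step 22
Reactants: 31 (2E)-4-methylpent-2-ene-1,4-diol
Product: 32 (2E)-4-hydroxy-4-methylpent-2-enal
Conditions: MnO2, CH2Cl2, 23 °C
Reagents that add atoms: none
Why: MnO2 oxidises the primary allylic alcohol selectively; the tertiary alcohol cannot be oxidised and the (E)-enal cannot form a lactol.

Step 23
Reactants: 27 dialdehyde; 32 (2E)-4-hydroxy-4-methylpent-2-enal
Product: 34 target, via aldol adduct 33 (not isolated)
Conditions: pyrrolidine (0.3 equiv), PhCO2H (0.3 equiv), 32 (3 equiv), CH2Cl2, 0 → 23 °C
Reagents that add atoms: none
Why: Amine-catalysed crossed aldol condensation: the enamine of the unhindered C17 aldehyde adds to the non-enolisable enal 32 and dehydration gives the thermodynamically preferred (12E)-dienal; the C11 aldehyde is α-branched next to a quaternary carbon and does not compete as the enamine partner, and an intramolecular aldol between C11 and C17 would need a four-membered ring.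

**Compound list**

1 | 2-methylcyclohexane-1,3-dione | CC1C(=O)CCCC1=O | starting material
2 | 2-chloro-2-methylcyclohexane-1,3-dione | CC1(Cl)C(=O)CCCC1=O | intermediate
3 | (3S)-2-chloro-3-hydroxy-2-methylcyclohexan-1-one (C2 epimers) | O=C1C(C)(Cl)[C@@H](O)CCC1 | intermediate
4 | (3S)-3-(tert-butyldimethylsilyloxy)-2-chloro-2-methylcyclohexan-1-one | O=C1C(C)(Cl)[C@@H](O[Si](C)(C)C(C)(C)C)CCC1 | intermediate
5 | (5S)-5-(tert-butyldimethylsilyloxy)-6-chloro-6-methyl-1-(trimethylsilyloxy)cyclohex-1-ene | C[Si](C)(C)OC1=CCC[C@H](O[Si](C)(C)C(C)(C)C)C1(C)Cl | intermediate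
6 | (3S)-3-(tert-butyldimethylsilyloxy)-2-chloro-2-methyl-6-(trimethylsilyloxy)cyclohexan-1-one | O=C1C(C)(Cl)[C@@H](O[Si](C)(C)C(C)(C)C)CCC1O[Si](C)(C)C | intermediate (not isolated)
7 | (3S)-3-(tert-butyldimethylsilyloxy)-2-chloro-6-hydroxy-2-methylcyclohexan-1-one | O=C1C(C)(Cl)[C@@H](O[Si](C)(C)C(C)(C)C)CCC1O | intermediate
8 | 4,4-diethoxybut-1-yne | C#CCC(OCC)OCC | starting material
9 | (4,4-diethoxybut-1-yn-1-yl)lithium | [Li]C#CCC(OCC)OCC | intermediate (not isolated)
10 | methyl 5,5-diethoxypent-2-ynoate | COC(=O)C#CCC(OCC)OCC | intermediate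
11 | methyl (2E)-3-(2,2-diethoxyethyl)penta-2,4-dienoate | COC(=O)/C=C(/C=C)CC(OCC)OCC | intermediate
12 | (2E)-3-(2,2-diethoxyethyl)penta-2,4-dien-1-ol | OC/C=C(/C=C)CC(OCC)OCC | intermediate
13 | dichlorodi(propan-2-yl)silane | CC(C)[Si](Cl)(Cl)C(C)C | starting material
14 | chloro(diisopropyl)silyl ether of ketol 7 | O=C1C(C)(Cl)[C@@H](O[Si](C)(C)C(C)(C)C)CCC1O[Si](Cl)(C(C)C)C(C)C | intermediate (not isolated)
15 | silicon-tethered α-chloro ketone (key-step precursor) | O=C1C(C)(Cl)[C@@H](O[Si](C)(C)C(C)(C)C)CCC1O[Si](C(C)C)(C(C)C)OC/C=C(/C=C)CC(OCC)OCC | intermediate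
16 | siloxy-substituted oxyallyl cation (zwitterion, lithium-bound in the medium) | C[C+]1C([O-])=C(O[Si](C(C)C)(C(C)C)OC/C=C(/C=C)CC(OCC)OCC)CC[C@@H]1O[Si](C)(C)C(C)(C)C | intermediate (not isolated)
17 | silylene-bridged bicyclo[4.3.1]decenone (key-step product) | C1(CC(OCC)OCC)=CC[C@@]2(C)C(=O)[C@]4(O[Si](C(C)C)(C(C)C)OC[C@H]14)CC[C@@H]2O[Si](C)(C)C(C)(C)C | intermediate
18 | C5 alcohol of 17 (C5 epimer undefined) | C1(CC(OCC)OCC)=CC[C@@]2(C)C(O)[C@]4(O[Si](C(C)C)(C(C)C)OC[C@H]14)CC[C@@H]2O[Si](C)(C)C(C)(C)C | intermediate
19 | potassium C5 xanthate | C1(CC(OCC)OCC)=CC[C@@]2(C)C(OC(=S)[S-])[C@]4(O[Si](C(C)C)(C(C)C)OC[C@H]14)CC[C@@H]2O[Si](C)(C)C(C)(C)C.[K+] | intermediate (not isolated)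
20 | C5 O-alkyl S-methyl xanthate | C1(CC(OCC)OCC)=CC[C@@]2(C)C(OC(=S)SC)[C@]4(O[Si](C(C)C)(C(C)C)OC[C@H]14)CC[C@@H]2O[Si](C)(C)C(C)(C)C | intermediate
21 | silylene-bridged bicyclo[4.3.1]decene, C5 = CH2 | C1(CC(OCC)OCC)=CC[C@@]2(C)C[C@]4(O[Si](C(C)C)(C(C)C)OC[C@H]14)CC[C@@H]2O[Si](C)(C)C(C)(C)C | intermediate
22 | ene triol (C6, C9, C11 hydroxyls; C1=C2) | OC[C@@H]1C(CC(OCC)OCC)=CC[C@@]2(C)C[C@]1(O)CC[C@@H]2O | intermediate
23 | saturated triol (C1 set) | OC[C@@H]1[C@@H](CC(OCC)OCC)CC[C@@]2(C)C[C@]1(O)CC[C@@H]2O | intermediate
24 | keto aldehyde (C9 ketone, C11 aldehyde) | O=C[C@@H]1[C@@H](CC(OCC)OCC)CC[C@@]2(C)C[C@]1(O)CCC2=O | intermediate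
25 | diol with inverted C9 | OC[C@@H]1[C@@H](CC(OCC)OCC)CC[C@@]2(C)C[C@]1(O)CC[C@H]2O | intermediate
26 | C11 aldehyde, C17 diethyl acetal | O=C[C@@H]1[C@@H](CC(OCC)OCC)CC[C@@]2(C)C[C@]1(O)CC[C@H]2O | intermediate
27 | dialdehyde (C11 and C17 formyl) | O=C[C@@H]1[C@@H](CC=O)CC[C@@]2(C)C[C@]1(O)CC[C@H]2O | intermediate
28 | 2-methylbut-3-yn-2-ol | CC(C)(O)C#C | starting material
29 | dilithio derivative of 28 | CC(C)(O[Li])C#C[Li] | intermediate (not isolated)
30 | 4-methylpent-2-yne-1,4-diol | CC(C)(O)C#CCO | intermediate
31 | (2E)-4-methylpent-2-ene-1,4-diol | CC(C)(O)/C=C/CO | intermediate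
32 | (2E)-4-hydroxy-4-methylpent-2-enal | CC(C)(O)/C=C/C=O | intermediate
33 | aldol adduct (C13 carbinol, C12 and C13 undefined) | CC(C)(O)/C=C/C(O)C(C=O)[C@H]1CC[C@@]2(C)C[C@](O)(CC[C@H]2O)[C@@H]1C=O | intermediate (not isolated)
34 | target | CC(C)(O)/C=C/C=C(/C=O)[C@H]1CC[C@@]2(C)C[C@](O)(CC[C@H]2O)[C@@H]1C=O | target

**Count and risks**

Total steps: 23. Longest linear sequence: 17 steps (steps 1–5, 9–19 and 23).

Step 10 (proposed new method). The lithium oxyallyl may be consumed by Favorskii contraction or by loss of HCl to the conjugated enone before the tethered diene reaches it, or the ring may close through the compact arrangement and give the C10 epimer. The fallback makes the same two bonds by the known untethered reaction. It sets out from ketol 7 and dienol 12: 7 is converted with TESCl and imidazole into the triethylsilyl ether of the ketol F1, and 12 likewise into the triethylsilyl ether of the dienol F2. Ionisation of F1 (Et3N, LiClO4–Et2O) with excess F2 is the established intermolecular (4+3) cycloaddition of an α-chlorocyclohexanone-derived oxyallyl cation with a 1,3-diene; without the tether the regio- and stereoisomers must be separated to obtain the bis(triethylsilyl) adduct F3. PPTS in ethanol removes both triethylsilyl groups while the TBS ether and the diethyl acetal stay, giving the keto diol F4, and iPr2Si(OTf)2 with 2,6-lutidine ties O6 to O11, which returns the material to the route at 17.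

Step 12. The potassium alkoxide at C5 may attack the adjacent silicon (silylene migration or ring opening) faster than it captures CS2, or the doubly neopentyl alkoxide may not be thioacylated cleanly. The fallback replaces the alkoxide/tin sequence by an electron-transfer deoxygenation. It sets out from alcohol 18, which is acylated under neutral conditions (4-methylbenzoyl chloride, DMAP, pyridine, 60 °C) to the C5 4-methylbenzoate F5; SmI2/HMPA in refluxing THF (Markó–Lam deoxygenation) then cleaves the C5–O bond and gives 21 directly.

Step 23. The dialdehyde may self-condense, the enamine may add in a conjugate sense to 32, or the amine may epimerise C10 or open the β-hydroxy aldehyde by retro-aldol cleavage. The fallback runs the condensation before the C11 aldehyde exists. It sets out from diol 25, which is silylated at the primary hydroxyl (TBSCl, imidazole) to the C11 silyl ether F6; PPTS in wet acetone frees the C17 aldehyde to give the mono-aldehyde F7. Condensation with 32 under the same amine catalysis then involves a single aldehyde and gives the silylated dienal F8; HF·pyridine removes the silyl group to give the hydroxy dienal F9, and TEMPO/PhI(OAc)2 oxidises the primary C11 alcohol in the presence of the C9 carbinol, rejoining the route at 34.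

Further compounds
F1 | step 10 | triethylsilyl ether of the ketol | O=C1C(C)(Cl)[C@@H](O[Si](C)(C)C(C)(C)C)CCC1O[Si](CC)(CC)CC
F2 | step 10 | triethylsilyl ether of the dienol | CC[Si](CC)(CC)OC/C=C(/C=C)CC(OCC)OCC
F3 | step 10 | bis(triethylsilyl) adduct (untethered cycloadduct, C6 and C11 OTES) | C1(CC(OCC)OCC)=CC[C@@]2(C)C(=O)[C@@](O[Si](CC)(CC)CC)([C@@H]1CO[Si](CC)(CC)CC)CC[C@@H]2O[Si](C)(C)C(C)(C)C
F4 | step 10 | keto diol (C6 and C11 hydroxyls, C5 ketone, C9 OTBS) | C1(CC(OCC)OCC)=CC[C@@]2(C)C(=O)[C@@](O)([C@@H]1CO)CC[C@@H]2O[Si](C)(C)C(C)(C)C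
F5 | step 12 | C5 4-methylbenzoate of 18 | C1(CC(OCC)OCC)=CC[C@@]2(C)C(OC(=O)c3ccc(C)cc3)[C@]4(O[Si](C(C)C)(C(C)C)OC[C@H]14)CC[C@@H]2O[Si](C)(C)C(C)(C)C
F6 | step 23 | C11 silyl ether of diol 25 | CC(C)(C)[Si](C)(C)OC[C@@H]1[C@@H](CC(OCC)OCC)CC[C@@]2(C)C[C@]1(O)CC[C@H]2O
F7 | step 23 | mono-aldehyde (C17 formyl, C11 OTBS) | CC(C)(C)[Si](C)(C)OC[C@@H]1[C@@H](CC=O)CC[C@@]2(C)C[C@]1(O)CC[C@H]2O
F8 | step 23 | silylated dienal (C11 OTBS) | CC(C)(O)/C=C/C=C(/C=O)[C@H]1CC[C@@]2(C)C[C@](O)(CC[C@H]2O)[C@@H]1CO[Si](C)(C)C(C)(C)C
F9 | step 23 | hydroxy dienal (C11 OH) | CC(C)(O)/C=C/C=C(/C=O)[C@H]1CC[C@@]2(C)C[C@](O)(CC[C@H]2O)[C@@H]1CO
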